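Assumption: the target SMILES contains no stereocentre, so the compound is achiral and there is no configuration to set. The route has not been run; yields and selectivities are expectations from the reaction types named.

**Retrosynthetic overview**
1. Target 10 comes from its ring A benzyl ether 9 by a final hydrogenolysis; 9 comes from the tridepside aldehyde 8 by CHO to COOH oxidation.
2. The B–C ester C–O bond is cut to give depside acid 6 and orsellinaldehyde 4; 6 comes from depside aldehyde 5 by the same oxidation.
3. Key disconnection: the ring A aryl–C(=O) bond, cut together with the A–B ester C–O bond. This gives aryl iodide 3 (aryl cation synthon) and CO plus the phenoxide of 4 (aryloxycarbonyl anion synthon), joined by palladium catalysis.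
4. Iodide 3 comes from 3-methoxy-5-methylphenol 1 by para-iodination and O-benzylation.
5. No ring is built: rings A, B and C are bought intact (1, 4, 4) and joined in the order A–B, then B–C.

**Route**

Step 1
Reactants: 1 3-methoxy-5-methylphenol
Product: 2 4-iodo-3-methoxy-5-methylphenol
Conditions: NIS (1.0 equiv), TsOH·H2O (10 mol %), MeCN, 0 °C to rt
Reagents that add atoms: N-iodosuccinimide, O=C1CCC(=O)N1I
Why: Electrophilic aromatic iodination in which the free OH is the strongest director and the acid-catalysed NIS protocol iodinates phenols para to OH, so iodine enters between OMe and CH3; the minor ortho isomer is removed by chromatography.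

Step 2
Reactants: 2 4-iodo-3-methoxy-5-methylphenol
Product: 3 5-(benzyloxy)-2-iodo-1-methoxy-3-methylbenzene
Conditions: BnBr (1.1 equiv), K2CO3 (1.5 equiv), DMF, rt
Reagents that add atoms: benzyl bromide, BrCc1ccccc1
Why: Williamson ether synthesis that masks the only free phenol, so that the iodide cannot acylate itself in step 3 and the acid cannot self-esterify in step 5.

Step 3
Reactants: 3 5-(benzyloxy)-2-iodo-1-methoxy-3-methylbenzene; 4 2,4-dihydroxy-6-methylbenzaldehyde (orsellinaldehyde, 1.5 equiv)
Product: 5 4-formyl-3-hydroxy-5-methylphenyl 4-(benzyloxy)-2-methoxy-6-methylbenzoate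
Conditions: Pd(OAc)2 (5 mol %), Xantphos (7.5 mol %), CO (5 bar), Et3N (3 equiv), toluene, 90 °C
Reagents that add atoms: carbon monoxide, [C-]#[O+]
Why: Palladium-catalysed three-component aryloxycarbonylation (Heck-type carbonylative esterification) in which zerovalent palladium inserts into the C–I bond, CO inserts, and the acidic, unhindered 4-OH phenoxide of 4 captures the aroyl–palladium species, so that two acceptor carbons (the C–I carbon and the CO carbon) are joined with CO/phenoxide acting as an aryloxycarbonyl-anion equivalent and the depside C–C and C–O bonds form in one operation; the 2-OH of 4 is hydrogen-bonded to the aldehyde and does not compete.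

Step 4
Reactants: 5 4-formyl-3-hydroxy-5-methylphenyl 4-(benzyloxy)-2-methoxy-6-methylbenzoate
Product: 6 4-{[4-(benzyloxy)-2-methoxy-6-methylbenzoyl]oxy}-2-hydroxy-6-methylbenzoic acid
Conditions: NaClO2 (3 equiv), NaH2PO4 (3 equiv), 2-methyl-2-butene (10 equiv), t-BuOH/THF/H2O, 0 °C to rt
Reagents that add atoms: sodium chlorite, [Na+].[O-]Cl=O
Why: Pinnick (Lindgren) oxidation, which converts hindered hydroxybenzaldehydes to acids at pH 4 without touching the aryl ester, while the alkene scavenges HOCl before it can chlorinate ring A.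

Step 5
Reactants: 6 4-{[4-(benzyloxy)-2-methoxy-6-methylbenzoyl]oxy}-2-hydroxy-6-methylbenzoic acid; 4 2,4-dihydroxy-6-methylbenzaldehyde (1.2 equiv)
Product: 8 4-formyl-3-hydroxy-5-methylphenyl 4-{[4-(benzyloxy)-2-methoxy-6-methylbenzoyl]oxy}-2-hydroxy-6-methylbenzoate, via O-acylisourea 7 (not isolated)
Conditions: DCC (1.1 equiv), toluene/THF, 0 °C to rt
Reagents that add atoms: none
Why: Carbodiimide dehydrative esterification of the kind used for depsides, in which only the 4-OH of 4 is nucleophilic because the ortho-hydroxyls of 6 and of 4 are locked in hydrogen bonds to their carbonyl groups.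

Step 6
Reactants: 8 4-formyl-3-hydroxy-5-methylphenyl 4-{[4-(benzyloxy)-2-methoxy-6-methylbenzoyl]oxy}-2-hydroxy-6-methylbenzoate
Product: 9 4-[(4-{[4-(benzyloxy)-2-methoxy-6-methylbenzoyl]oxy}-2-hydroxy-6-methylbenzoyl)oxy]-2-hydroxy-6-methylbenzoic acid
Conditions: NaClO2 (3 equiv), NaH2PO4 (3 equiv), 2-methyl-2-butene (10 equiv), t-BuOH/THF/H2O, 0 °C to rt
Reagents that add atoms: sodium chlorite, [Na+].[O-]Cl=O
Why: Second Pinnick oxidation under the conditions proven in step 4, leaving both depside esters intact.

Step 7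
Reactants: 9 4-[(4-{[4-(benzyloxy)-2-methoxy-6-methylbenzoyl]oxy}-2-hydroxy-6-methylbenzoyl)oxy]-2-hydroxy-6-methylbenzoic acid
Product: 10 umbilicaric acid, 4-[(4-{[4-hydroxy-2-methoxy-6-methylbenzoyl]oxy}-2-hydroxy-6-methylbenzoyl)oxy]-2-hydroxy-6-methylbenzoic acid
Conditions: H2 (1 atm), palladium on carbon (10% Pd/C), EtOAc/THF, rt
Reagents that add atoms: none
Why: Heterogeneous hydrogenolysis of the single benzyl ether, under which aryl esters, the carboxylic acid and the phenols are inert, as in classical depside end-games.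

**Compound list**
1 | 3-methoxy-5-methylphenol (orcinol monomethyl ether) | COc1cc(C)cc(O)c1 | starting material
2 | 4-iodo-3-methoxy-5-methylphenol | COc1cc(O)cc(C)c1I | intermediate
3 | 5-(benzyloxy)-2-iodo-1-methoxy-3-methylbenzene | COc1cc(OCc2ccccc2)cc(C)c1I | intermediate
4 | 2,4-dihydroxy-6-methylbenzaldehyde (orsellinaldehyde) | Cc1cc(O)cc(O)c1C=O | starting material
5 | 4-formyl-3-hydroxy-5-methylphenyl 4-(benzyloxy)-2-methoxy-6-methylbenzoate | COc1cc(OCc2ccccc2)cc(C)c1C(=O)Oc1cc(C)c(C=O)c(O)c1 | intermediate
6 | 4-{[4-(benzyloxy)-2-methoxy-6-methylbenzoyl]oxy}-2-hydroxy-6-methylbenzoic acid | COc1cc(OCc2ccccc2)cc(C)c1C(=O)Oc1cc(C)c(C(=O)O)c(O)c1 | intermediate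
7 | O-acylisourea of acid 6 with DCC (not isolated) | COc1cc(OCc2ccccc2)cc(C)c1C(=O)Oc1cc(C)c(C(=O)OC(=NC2CCCCC2)NC2CCCCC2)c(O)c1 | intermediate
8 | 4-formyl-3-hydroxy-5-methylphenyl 4-{[4-(benzyloxy)-2-methoxy-6-methylbenzoyl]oxy}-2-hydroxy-6-methylbenzoate | COc1cc(OCc2ccccc2)cc(C)c1C(=O)Oc1cc(C)c(C(=O)Oc2cc(C)c(C=O)c(O)c2)c(O)c1 | intermediate
9 | 4-[(4-{[4-(benzyloxy)-2-methoxy-6-methylbenzoyl]oxy}-2-hydroxy-6-methylbenzoyl)oxy]-2-hydroxy-6-methylbenzoic acid | COc1cc(OCc2ccccc2)cc(C)c1C(=O)Oc1cc(C)c(C(=O)Oc2cc(C)c(C(=O)O)c(O)c2)c(O)c1 | intermediate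
10 | umbilicaric acid | COc1cc(O)cc(C)c1C(=O)Oc1cc(C)c(C(=O)Oc2cc(C)c(C(=O)O)c(O)c2)c(O)c1 | target

**Totals**
Total step count: 7. Longest linear sequence: 7 (1 to 10; compound 4 is bought and used in steps 3 and 5).

**Steps most likely to fail, with fallbacks**

Step 3 (key carbonylative esterification). The iodide is flanked by OMe and CH3, so CO insertion and capture by a weakly nucleophilic, functionalised phenoxide may be slow, and reduction of the iodide may compete. The fallback sets out from 3 and comes back at 5. It keeps the carbonylative C–C bond formation but uses water, the smallest nucleophile: Pd(OAc)2/Xantphos, CO, K2CO3, dioxane/H2O, 90 °C, then acid, gives 4-(benzyloxy)-2-methoxy-6-methylbenzoic acid F1. TFAA in toluene at rt then converts this acid into 4-(benzyloxy)-2-methoxy-6-methylbenzoic trifluoroacetic anhydride F2 (not isolated). This hindered acyl donor ionises towards the acylium ion and acylates the 4-OH of 4 to give 5.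

Step 1 (regioselective iodination). Attack ortho to OH (para to OMe) may compete and the isomers may be hard to separate. The fallback sets out from 1 and comes back at 3. Bu4NBr3 in CH2Cl2 at rt, a reagent known for para-selective monobromination of phenols, gives 4-bromo-3-methoxy-5-methylphenol F3. BnBr/K2CO3 in DMF gives 5-(benzyloxy)-2-bromo-1-methoxy-3-methylbenzene F4. Bromine–lithium exchange with n-BuLi in THF at −78 °C gives [4-(benzyloxy)-2-methoxy-6-methylphenyl]lithium F5 (not isolated), which is quenched with I2 to give 3.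

Step 6 (late Pinnick oxidation). The tridepside aldehyde 8 is sparingly soluble, and a stalled reaction or chlorination of the electron-rich ring A would cost advanced material. The fallback sets out from 6 and comes back at 10; it brings ring C in at the acid oxidation level so that no late oxidation is needed. Commercial orsellinic acid (2,4-dihydroxy-6-methylbenzoic acid) with BnBr/KHCO3 in DMF gives benzyl 2,4-dihydroxy-6-methylbenzoate F6. DCC coupling of 6 with this ester, again through 7, gives benzyl 4-[(4-{[4-(benzyloxy)-2-methoxy-6-methylbenzoyl]oxy}-2-hydroxy-6-methylbenzoyl)oxy]-2-hydroxy-6-methylbenzoate F7. H2 with palladium on carbon (10% Pd/C) in EtOAc/THF removes both benzyl groups to give 10.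

**Further compounds**
F1 | step 3 | 4-(benzyloxy)-2-methoxy-6-methylbenzoic acid | COc1cc(OCc2ccccc2)cc(C)c1C(=O)O
F2 | step 3 | 4-(benzyloxy)-2-methoxy-6-methylbenzoic trifluoroacetic anhydride | COc1cc(OCc2ccccc2)cc(C)c1C(=O)OC(=O)C(F)(F)F
F3 | step 1 | 4-bromo-3-methoxy-5-methylphenol | COc1cc(O)cc(C)c1Br
F4 | step 1 | 5-(benzyloxy)-2-bromo-1-methoxy-3-methylbenzene | COc1cc(OCc2ccccc2)cc(C)c1Br
F5 | step 1 | [4-(benzyloxy)-2-methoxy-6-methylphenyl]lithium | COc1cc(OCc2ccccc2)cc(C)c1[Li]
F6 | step 6 | benzyl 2,4-dihydroxy-6-methylbenzoate | Cc1cc(O)cc(O)c1C(=O)OCc1ccccc1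
F7 | step 6 | benzyl 4-[(4-{[4-(benzyloxy)-2-methoxy-6-methylbenzoyl]oxy}-2-hydroxy-6-methylbenzoyl)oxy]-2-hydroxy-6-methylbenzoate | COc1cc(OCc2ccccc2)cc(C)c1C(=O)Oc1cc(C)c(C(=O)Oc2cc(C)c(C(=O)OCc3ccccc3)c(O)c2)c(O)c1
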